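The route rests on the bond between C9, the ring-B methine lying between the methyl-bearing alkene carbon C8 and the quaternary ring-fusion carbon C10, and the side-chain methylene C11. In the precursor, bicyclic enone 5, C8 is still a ketone and C6=C7 is unsaturated, so C9 is the only enolisable carbon. Kinetic α′-alkylation of its lithium dienolate with the linalool-derived iodide 11, which already carries the C13 carbinol centre, joins the two halves and sets C9 in one operation by axial attack anti to the angular C10 methyl. The C8 carbonyl then becomes the C7=C8 methyl-alkene through 1,4-reduction, enol triflation and methylation. (Labdane-type locants: ring A = C1–C5/C10 with Br on C3; ring B = C5–C10.)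

Key step: step 8

Assumption: the antipode of the thiophosphoramide catalyst that leads to the (4aS,6R,8aS) series of 4 is the one used, and (E)-geranylacetone and (R)-(−)-linalool are taken as commercial materials of high isomeric and enantiomeric purity.

Step 1
Reactants: 1 (5E)-6,10-dimethylundeca-5,9-dien-2-one ((E)-geranylacetone)
Product: 3 (5E)-6,10-dimethylundeca-1,5,9-trien-2-yl acetate, via kinetic lithium enolate 2 (not isolated)
Conditions: LDA (commercial solution), THF, −78 °C; Ac2O, −78 → 0 °C
Reagents that add atoms: acetic anhydride CC(=O)OC(C)=O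
Why: Kinetic deprotonation of the methyl ketone on its CH3 side and O-acylation of the lithium enolate should give the terminal enol acetate (enol ester formation), with no stereocentre formed and the 5E alkene untouched.

Step 2
Reactants: 3 (5E)-6,10-dimethylundeca-1,5,9-trien-2-yl acetate
Product: 4 (4aS,6R,8aS)-6-bromo-5,5,8a-trimethyloctahydronaphthalen-2(1H)-one (trans-fused, Br equatorial and cis to the angular methyl)
Conditions: chiral BINOL-derived thiophosphoramide (10 mol %), DBDMH, toluene/CH2Cl2, −90 °C; aq. NaHCO3
Reagents that add atoms: 1,3-dibromo-5,5-dimethylhydantoin (DBDMH) CC1(C)N(Br)C(=O)N(Br)C1=O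
Why: Proposed new method: the P=S Lewis base of the catalyst should activate DBDMH as a chiral bromosulfonium that transfers Br+ face-selectively to the distal trisubstituted alkene (the enol acetate is far less nucleophilic toward Br+), after which anti-periplanar chair–chair cyclisation through the 5E alkene and capture of the C10 cation by the enol acetate carbon C9, with loss of the acetyl group, should give the trans-decalone; the relative configuration at C3, C5 and C10 follows from the chair–chair transition state and the absolute configuration from the catalyst; the closest known reaction type is the catalytic asymmetric bromonium-induced cyclisation of arene-terminated polyenes with this catalyst class, together with racemic haliranium-induced polyene cyclisations that tolerate non-aromatic terminators.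

Step 3
Reactants: 4 (4aS,6R,8aS)-6-bromo-5,5,8a-trimethyloctahydronaphthalen-2(1H)-one
Product: 5 (4aS,6R,8aS)-6-bromo-5,5,8a-trimethyl-4a,5,6,7,8,8a-hexahydronaphthalen-2(1H)-one
Conditions: IBX, DMSO, 70 °C
Reagents that add atoms: none
Why: IBX dehydrogenation of a ketone to its enone can only install C6=C7, because C9 is flanked by the quaternary C10 and has no hydrogen-bearing neighbour to lose; no stereocentre is touched.

Step 4
Reactants: 6 (R)-(−)-linalool, (3R)-3,7-dimethylocta-1,6-dien-3-ol
Product: 8 (5R)-5-ethenyl-5-methyloxolan-2-ol (lactol; both anomers), via hydroxy aldehyde 7 (not isolated)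
Conditions: O3, CH2Cl2/MeOH, −78 °C (Sudan Red 7B end-point); Me2S, −78 °C → rt
Reagents that add atoms: ozone [O-][O+]=O
Why: Chemoselective ozonolysis should cleave the electron-rich trisubstituted alkene well before the vinyl group, and the resulting 4-hydroxy aldehyde closes spontaneously to the lactol, with the tertiary carbinol centre untouched.

Step 5
Reactants: 8 (5R)-5-ethenyl-5-methyloxolan-2-ol
Product: 9 (3R)-5-iodo-3-methylpent-1-en-3-yl formate
Conditions: PhI(OAc)2, I2, CH2Cl2, hν (visible), rt
Reagents that add atoms: iodine II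
Why: Suárez-type hypoiodite reaction: the anomeric alkoxy radical undergoes β-scission of the ring C–C bond to a formate and a primary radical that is trapped by iodine, so both anomers converge on one iodide one carbon shorter, and the quaternary stereocentre is retained.

Step 6
Reactants: 9 (3R)-5-iodo-3-methylpent-1-en-3-yl formate
Product: 10 (3R)-5-iodo-3-methylpent-1-en-3-ol
Conditions: K2CO3 (cat.), MeOH, 0 °C
Reagents that add atoms: none
Why: Base-catalysed transesterification removes the unhindered formyl group quickly, while low temperature and catalytic base should prevent oxetane closure or iodide displacement.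

Step 7
Reactants: 10 (3R)-5-iodo-3-methylpent-1-en-3-ol
Product: 11 triethyl{[(3R)-5-iodo-3-methylpent-1-en-3-yl]oxy}silane
Conditions: TESOTf, 2,6-lutidine, CH2Cl2, −78 → 0 °C
Reagents that add atoms: triethylsilyl trifluoromethanesulfonate CC[Si](CC)(CC)OS(=O)(=O)C(F)(F)F
Why: Silyl triflate with a hindered pyridine base is the standard silylation of tertiary alcohols and leaves the primary iodide and the vinyl group untouched.

Step 8
Reactants: 5 (4aS,6R,8aS)-6-bromo-5,5,8a-trimethyl-4a,5,6,7,8,8a-hexahydronaphthalen-2(1H)-one; 11 triethyl{[(3R)-5-iodo-3-methylpent-1-en-3-yl]oxy}silane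
Product: 13 (1R,4aS,6R,8aR)-6-bromo-5,5,8a-trimethyl-1-[(3R)-3-methyl-3-(triethylsilyloxy)pent-4-en-1-yl]-4a,5,6,7,8,8a-hexahydronaphthalen-2(1H)-one, via lithium dienolate 12 (not isolated)
Conditions: LDA (commercial solution), THF, −78 °C; 11, HMPA, −78 → −20 °C
Reagents that add atoms: none
Why: LDA removes a C9 hydrogen of 5 under kinetic control (C7 is vinylic and γ-deprotonation at C5 is slower), giving the cross-conjugated lithium dienolate 12, which attacks the primary iodide 11 at C11 in an SN2 reaction. The closest known reaction type is the kinetic α′-alkylation of cyclohexenone lithium enolates next to a quaternary carbon (isophorone-type alkylations). No ring is closed. The new stereocentre C9 is controlled by the substrate: stereoelectronically preferred axial attack on the enolate coincides with the face anti to the axial C10 methyl, so C11 should enter trans to that methyl and cis to H-5, as the target requires. The step needs C- over O-alkylation and α′- over γ-alkylation, which the lithium counter-ion, the soft primary iodide, HMPA and low temperature should secure; C13 in 11 is not involved.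

Step 9
Reactants: 13 (1R,4aS,6R,8aR)-6-bromo-5,5,8a-trimethyl-1-[(3R)-3-methyl-3-(triethylsilyloxy)pent-4-en-1-yl]-4a,5,6,7,8,8a-hexahydronaphthalen-2(1H)-one
Product: 15 (1R,4aS,6R,8aR)-6-bromo-5,5,8a-trimethyl-1-[(3R)-3-methyl-3-(triethylsilyloxy)pent-4-en-1-yl]-1,4,4a,5,6,7,8,8a-octahydronaphthalen-2-yl trifluoromethanesulfonate, via lithium enolate 14 (not isolated)
Conditions: L-Selectride, THF, −78 °C; PhNTf2, −78 → 0 °C
Reagents that add atoms: N-phenylbis(trifluoromethanesulfonimide) O=S(=O)(N(c1ccccc1)S(=O)(=O)C(F)(F)F)C(F)(F)F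
Why: Conjugate reduction of the β-unsubstituted cyclohexenone by the bulky borohydride gives the C7=C8 enolate regiospecifically, and O-triflation fixes it as the enol triflate; C9 is not deprotonated, so its configuration is kept.

Step 10
Reactants: 15 (1R,4aS,6R,8aR)-6-bromo-5,5,8a-trimethyl-1-[(3R)-3-methyl-3-(triethylsilyloxy)pent-4-en-1-yl]-1,4,4a,5,6,7,8,8a-octahydronaphthalen-2-yl trifluoromethanesulfonate
Product: 16 {[(3R)-5-[(1S,4aS,6R,8aS)-6-bromo-2,5,5,8a-tetramethyl-1,4,4a,5,6,7,8,8a-octahydronaphthalen-1-yl]-3-methylpent-1-en-3-yl]oxy}triethylsilane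
Conditions: MeZnCl (commercial solution, 3 equiv), Pd(PPh3)4 (5 mol %), THF, rt
Reagents that add atoms: methylzinc chloride C[Zn]Cl
Why: Negishi cross-coupling of the vinyl triflate installs the C8 methyl with the alkene fixed at C7=C8; transmetalation from zinc is expected to outrun Heck closure onto the distal vinyl group, and Pd(0)/PPh3 should not insert into the hindered secondary C–Br bond.

Step 11
Reactants: 16 {[(3R)-5-[(1S,4aS,6R,8aS)-6-bromo-2,5,5,8a-tetramethyl-1,4,4a,5,6,7,8,8a-octahydronaphthalen-1-yl]-3-methylpent-1-en-3-yl]oxy}triethylsilane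
Product: 17 (3R)-5-[(1S,4aS,6R,8aS)-6-bromo-2,5,5,8a-tetramethyl-1,4,4a,5,6,7,8,8a-octahydronaphthalen-1-yl]-3-methylpent-1-en-3-ol (target)
Conditions: TBAF, THF, 0 °C → rt
Reagents that add atoms: none
Why: Fluoride-mediated desilylation frees the tertiary alcohol; the equatorial neopentyl-type bromide has no anti-periplanar hydrogen and should resist elimination and substitution.

Compound list
1 | (5E)-6,10-dimethylundeca-5,9-dien-2-one ((E)-geranylacetone) | CC(C)=CCC/C(C)=C/CCC(C)=O | starting material
2 | lithium (5E)-6,10-dimethylundeca-1,5,9-trien-2-olate (kinetic enolate of 1) | CC(C)=CCC/C(C)=C/CCC(=C)O[Li] | intermediate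
3 | (5E)-6,10-dimethylundeca-1,5,9-trien-2-yl acetate | CC(C)=CCC/C(C)=C/CCC(=C)OC(C)=O | intermediate
4 | (4aS,6R,8aS)-6-bromo-5,5,8a-trimethyloctahydronaphthalen-2(1H)-one | O=C1CC[C@@H]2C(C)(C)[C@H](Br)CC[C@@]2(C)C1 | intermediate
5 | (4aS,6R,8aS)-6-bromo-5,5,8a-trimethyl-4a,5,6,7,8,8a-hexahydronaphthalen-2(1H)-one | O=C1C=C[C@@H]2C(C)(C)[C@H](Br)CC[C@@]2(C)C1 | intermediate
6 | (R)-(−)-linalool, (3R)-3,7-dimethylocta-1,6-dien-3-ol | C=C[C@](C)(O)CCC=C(C)C | starting material
7 | (4R)-4-hydroxy-4-methylhex-5-enal | C=C[C@](C)(O)CCC=O | intermediate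
8 | (5R)-5-ethenyl-5-methyloxolan-2-ol (lactol, both anomers) | C=C[C@@]1(C)CCC(O)O1 | intermediate
9 | (3R)-5-iodo-3-methylpent-1-en-3-yl formate | C=C[C@](C)(OC=O)CCI | intermediate
10 | (3R)-5-iodo-3-methylpent-1-en-3-ol | C=C[C@](C)(O)CCI | intermediate
11 | triethyl{[(3R)-5-iodo-3-methylpent-1-en-3-yl]oxy}silane | C=C[C@](C)(O[Si](CC)(CC)CC)CCI | intermediate
12 | lithium (4aS,6R,8aR)-6-bromo-5,5,8a-trimethyl-4a,5,6,7,8,8a-hexahydronaphthalen-2-olate (cross-conjugated dienolate of 5) | C1=C(O[Li])C=C[C@@H]2C(C)(C)[C@H](Br)CC[C@]21C | intermediate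
13 | (1R,4aS,6R,8aR)-6-bromo-5,5,8a-trimethyl-1-[(3R)-3-methyl-3-(triethylsilyloxy)pent-4-en-1-yl]-4a,5,6,7,8,8a-hexahydronaphthalen-2(1H)-one (side chain trans to the angular methyl) | C=C[C@](C)(O[Si](CC)(CC)CC)CC[C@H]1C(=O)C=C[C@@H]2C(C)(C)[C@H](Br)CC[C@]21C | intermediate
14 | lithium (1R,4aS,6R,8aR)-6-bromo-5,5,8a-trimethyl-1-[(3R)-3-methyl-3-(triethylsilyloxy)pent-4-en-1-yl]-1,4,4a,5,6,7,8,8a-octahydronaphthalen-2-olate | C=C[C@](C)(O[Si](CC)(CC)CC)CC[C@H]1C(O[Li])=CC[C@@H]2C(C)(C)[C@H](Br)CC[C@]21C | intermediate
15 | (1R,4aS,6R,8aR)-6-bromo-5,5,8a-trimethyl-1-[(3R)-3-methyl-3-(triethylsilyloxy)pent-4-en-1-yl]-1,4,4a,5,6,7,8,8a-octahydronaphthalen-2-yl trifluoromethanesulfonate | C=C[C@](C)(O[Si](CC)(CC)CC)CC[C@H]1C(OS(=O)(=O)C(F)(F)F)=CC[C@@H]2C(C)(C)[C@H](Br)CC[C@]21C | intermediate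
16 | {[(3R)-5-[(1S,4aS,6R,8aS)-6-bromo-2,5,5,8a-tetramethyl-1,4,4a,5,6,7,8,8a-octahydronaphthalen-1-yl]-3-methylpent-1-en-3-yl]oxy}triethylsilane | C=C[C@](C)(O[Si](CC)(CC)CC)CC[C@H]1C(C)=CC[C@@H]2C(C)(C)[C@H](Br)CC[C@]21C | intermediate
17 | (3R)-5-[(1S,4aS,6R,8aS)-6-bromo-2,5,5,8a-tetramethyl-1,4,4a,5,6,7,8,8a-octahydronaphthalen-1-yl]-3-methylpent-1-en-3-ol | C=C[C@](C)(O)CC[C@H]1C(C)=CC[C@@H]2C(C)(C)[C@H](Br)CC[C@]21C | target

Total step count: 11. Longest linear sequence: 8 steps (6 → 17, steps 4 to 11).

Steps most likely to fail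

Step 2 (Proposed new method). Enantio-induction may be lost with a non-aromatic terminator, Br+ may attack the enol acetate, or the cation may be quenched after the first ring closure. The fallback sets out from 3 and uses known chemistry. Racemic bromonium-induced polyene cyclisation with the achiral reagent bromodiethylsulfonium bromopentachloroantimonate (MeNO2, −25 °C) would give 4 together with its mirror image, (4aR,6S,8aR)-6-bromo-5,5,8a-trimethyloctahydronaphthalen-2(1H)-one F1. An enzymatic kinetic resolution with an NADPH-dependent ketoreductase (alcohol dehydrogenase class, chosen from a commercial panel, isopropanol as terminal reductant) would then reduce only the unwanted enantiomer to (2R,4aR,6S,8aR)-6-bromo-5,5,8a-trimethyldecahydronaphthalen-2-ol F2 (the equatorial epimer is drawn; which epimer forms depends on the enzyme). Unreacted ketone is separated by chromatography and the route is rejoined at 4.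

Step 8 (key step). C-alkylation at the neopentyl-type enolate carbon may be slow enough for proton transfer to the extended dienolate or for O-alkylation to take over. The fallback sets out from 5 and reverses the polarity of the coupling. Dienolate 12 is brominated (NBS, −78 °C) to 1,6-dibromo-5,5,8a-trimethyl-4a,5,6,7,8,8a-hexahydronaphthalen-2(1H)-one F3 (either C1 epimer serves), and iodide 11 is converted with zinc dust and LiCl in THF into [(3R)-3-methyl-3-(triethylsilyloxy)pent-4-en-1-yl]zinc iodide F4. A nickel/pybox-catalysed Negishi coupling of the secondary α-bromo ketone with the alkylzinc reagent would pass through the planar C9 α-keto radical, so both bromide epimers should converge on capture anti to the C10 methyl, and the route is rejoined at 13.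

Step 5. Acetyl hypoiodite may add to the vinyl group, and the lactol may be over-oxidised to the lactone instead of fragmenting. The fallback sets out from 8 and cuts the same carbon–carbon bond by decarboxylation. The lactol is oxidised (Ag2CO3 on Celite) to (5R)-5-ethenyl-5-methyloxolan-2-one F5. Saponification (LiOH), silylation (TESOTf, 2,6-lutidine) and cleavage of the silyl ester on K2CO3/MeOH work-up give (4R)-4-methyl-4-(triethylsilyloxy)hex-5-enoic acid F6, which is coupled with N-hydroxyphthalimide (DIC) to 1,3-dioxoisoindolin-2-yl (4R)-4-methyl-4-(triethylsilyloxy)hex-5-enoate F7. Visible-light iododecarboxylation (LiI, catalytic PPh3, blue LED) would give the iodide directly, and the route is rejoined at 11, so that steps 6 and 7 are no longer needed.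

Further compounds
F1 | step 2 | (4aR,6S,8aR)-6-bromo-5,5,8a-trimethyloctahydronaphthalen-2(1H)-one | O=C1CC[C@H]2C(C)(C)[C@@H](Br)CC[C@]2(C)C1
F2 | step 2 | (2R,4aR,6S,8aR)-6-bromo-5,5,8a-trimethyldecahydronaphthalen-2-ol | O[C@@H]1CC[C@H]2C(C)(C)[C@@H](Br)CC[C@]2(C)C1
F3 | step 8 | (4aR,6R,8aR)-1,6-dibromo-5,5,8a-trimethyl-4a,5,6,7,8,8a-hexahydronaphthalen-2(1H)-one (C1 epimers) | BrC1C(=O)C=C[C@@H]2C(C)(C)[C@H](Br)CC[C@]21C
F4 | step 8 | [(3R)-3-methyl-3-(triethylsilyloxy)pent-4-en-1-yl]zinc iodide | C=C[C@](C)(O[Si](CC)(CC)CC)CC[Zn]I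
F5 | step 5 | (5R)-5-ethenyl-5-methyloxolan-2-one | C=C[C@@]1(C)CCC(=O)O1
F6 | step 5 | (4R)-4-methyl-4-(triethylsilyloxy)hex-5-enoic acid | C=C[C@](C)(O[Si](CC)(CC)CC)CCC(=O)O
F7 | step 5 | 1,3-dioxoisoindolin-2-yl (4R)-4-methyl-4-(triethylsilyloxy)hex-5-enoate | C=C[C@](C)(O[Si](CC)(CC)CC)CCC(=O)ON1C(=O)c2ccccc2C1=O
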